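## Retrosynthetic overview

1. The butenolide is made last: copper-catalysed anti-carbomagnesiation and CO2 trapping of a C16 propargylic alcohol forms C17–C25 and C18–C19, and a Tamao oxidation frees the second CH2OH.
2. The (Z)-C13=C14 alkene comes from a silicon-tethered ring-closing metathesis between a 2-substituted allylic alcohol and an (R)-enynol (C16 from a Keck allylation); C12–C13 from a Kumada coupling with 2-bromoallyl alcohol.
3. Key step: ring B is closed by radical cyclisation of a tertiary bromide onto the central carbon of an allene, forming the C9–C10 bond, the quaternary C10 centre and the C8=C9 alkene together.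
4. The allene comes from a vinyl-substituted ring A by hydroboration and copper-catalysed coupling with a propargylic phosphate; C5 is set by asymmetric conjugate addition to an enone made by Robinson annulation.
5. Ring order: ring A (step 1), ring B (step 8), a temporary eight-membered silacycle (step 12, opened in step 13), butenolide (step 14).

Assumption: atom labels C1–C25 follow the usual sesterterpenoid numbering (C5/C10 ring fusion, C16 butenolide stereocentre, C24 and C25 the two CH2OH carbons), and organometallic transfer reagents and CO2 are treated as reagents.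

Abbreviation used in names: Dec = (4aS,8aS)-2,5,5,8a-tetramethyl-3,4,4a,5,6,7,8,8a-octahydronaphthalen-1-yl.

## Route

Step 1
Reactants: 1 2-methylpropanal; 2 pent-1-en-3-one
Product: 4 2,4,4-trimethylcyclohex-2-en-1-one, via 2,2-dimethyl-5-oxoheptanal 3 (not isolated)
Conditions: conc. H2SO4 (cat.), PhH, 50 °C then reflux (Dean–Stark)
Reagents that add atoms: none
Why: Acid-catalysed Robinson annulation, in which Michael addition of the aldehyde enol to the vinyl ketone is followed by aldol condensation of the ethyl CH2 onto the non-enolisable aldehyde, the only closure that gives a six-membered ring; no stereocentre is formed.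

Step 2
Reactants: 4 2,4,4-trimethylcyclohex-2-en-1-one
Product: 6 (3S)-3-ethenyl-2,4,4-trimethylcyclohex-1-en-1-yl trifluoromethanesulfonate, via magnesium enolate 5 (not isolated)
Conditions: CH2=CHMgBr (1.3 equiv), CuBr·SMe2 (5 mol %), (R)-1-[(S)-2-(diphenylphosphino)ferrocenyl]ethyldicyclohexylphosphine (6 mol %), t-BuOMe, −78 °C; then PhNTf2, DMPU, −78 → 0 °C; aq. NH4Cl
Reagents that add atoms: vinylmagnesium bromide C=C[Mg]Br; N-phenylbis(trifluoromethanesulfonimide) O=S(=O)(N(c1ccccc1)S(=O)(=O)C(F)(F)F)C(F)(F)F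
Why: Copper/diphosphine-catalysed asymmetric conjugate addition of a Grignard reagent, by analogy with 2-substituted and 4,4-disubstituted cyclohexenones, delivers vinyl to one enone face and sets C5 as (S) (the ligand antipode is chosen for this sense; its mirror image gives the enantiomer), and the regiodefined enolate is O-triflated in the same flask.

Step 3
Reactants: 6 (3S)-3-ethenyl-2,4,4-trimethylcyclohex-1-en-1-yl trifluoromethanesulfonate
Product: 7 (6S)-6-ethenyl-1,5,5-trimethylcyclohex-1-ene
Conditions: Pd(OAc)2 (5 mol %), PPh3 (10 mol %), HCO2H, n-Bu3N, DMF, 60 °C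
Reagents that add atoms: none
Why: Palladium-catalysed formate reduction of an enol triflate replaces OTf by H and leaves the allylic stereocentre and the vinyl group untouched.

Step 4
Reactants: 8 chloroacetaldehyde (anhydrous, freshly distilled)
Product: 9 1-chloropent-3-yn-2-ol (racemic)
Conditions: MeC≡CMgBr, THF, −78 → 0 °C; aq. NH4Cl
Reagents that add atoms: prop-1-ynylmagnesium bromide CC#C[Mg]Br
Why: Grignard 1,2-addition to an aldehyde; the carbinol centre is left racemic because it disappears when the allene is formed.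

Step 5
Reactants: 9 1-chloropent-3-yn-2-ol
Product: 10 1-chloropent-3-yn-2-yl diethyl phosphate (racemic)
Conditions: ClP(O)(OEt)2, pyridine, DMAP (cat.), CH2Cl2, 0 °C
Reagents that add atoms: diethyl chlorophosphate CCOP(=O)(Cl)OCC
Why: O-Phosphorylation of the secondary propargylic alcohol installs the leaving group for the copper-mediated SN2′ substitution.

Step 6
Reactants: 7 (6S)-6-ethenyl-1,5,5-trimethylcyclohex-1-ene; 10 1-chloropent-3-yn-2-yl diethyl phosphate
Product: 12 (6S)-6-(6-chloro-3-methylhexa-3,4-dien-1-yl)-1,5,5-trimethylcyclohex-1-ene, via alkylborane 11 (not isolated)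
Conditions: 9-BBN-H, THF, 0 °C → rt; then 10 (1.3 equiv), CuOAc (10 mol %), KOt-Bu (1.0 equiv), THF, 40 °C
Reagents that add atoms: none
Why: 9-BBN hydroborates only the monosubstituted vinyl group, and copper-catalysed γ-selective coupling of the alkylborane with the propargylic phosphate (anti-SN2′ allene synthesis) puts the alkyl group on the methyl-bearing alkyne carbon; the allene axis forms as a mixture that converges in step 8 and C5 is unaffected.

Step 7
Reactants: 12 (6S)-6-(6-chloro-3-methylhexa-3,4-dien-1-yl)-1,5,5-trimethylcyclohex-1-ene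
Product: 13 (2S)-1-bromo-2-(6-chloro-3-methylhexa-3,4-dien-1-yl)-1,3,3-trimethylcyclohexane
Conditions: HBr (1.05 equiv, anhydrous), CH2Cl2, −78 °C, 15 min; used crude
Reagents that add atoms: hydrogen bromide Br
Why: Ionic Markovnikov hydrobromination, in which the trisubstituted ring alkene is protonated to a tertiary cation much faster than the allene (central-carbon protonation gives a non-conjugated, vinyl-destabilised cation) and the primary chloride is inert; the new C–Br centre is a mixture that is erased in step 8.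

Step 8
Reactants: 13 (2S)-1-bromo-2-(6-chloro-3-methylhexa-3,4-dien-1-yl)-1,3,3-trimethylcyclohexane
Product: 14 (4aS,8aS)-1-(2-chloroethyl)-2,5,5,8a-tetramethyl-3,4,4a,5,6,7,8,8a-octahydronaphthalene
Conditions: Bu3SnH (1.5 equiv) and AIBN (0.2 equiv) by syringe pump over 8 h, PhH (5 mM), 80 °C
Reagents that add atoms: none
Why: Proposed new method: bromine abstraction gives the tertiary C10 radical, which adds through a chair-like transition state to the central (sp) carbon of the allene (attack at the methyl-bearing terminus would join two fully substituted carbons) to close ring B and form the C9–C10 bond, the equatorial C5 side chain forcing the C10 methyl trans to H-5 so that the quaternary centre is (8aS), and the allyl radical then takes hydrogen from Bu3SnH at its less hindered CH terminus to leave the tetrasubstituted C8=C9 alkene; the closest known chemistry is tin-hydride radical cyclisation onto the central carbon of allenes and the trans-selective second ring closure of radical polyene cyclisations.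

Step 9
Reactants: 14 Dec-CH2CH2Cl [(4aS,8aS)-1-(2-chloroethyl)-2,5,5,8a-tetramethyl-3,4,4a,5,6,7,8,8a-octahydronaphthalene]; 15 2-bromoprop-2-en-1-ol
Product: 18 4-(Dec)-2-methylidenebutan-1-ol, via sodium 2-bromoprop-2-en-1-olate 16 (not isolated), via Grignard reagent 17 (not isolated)
Conditions: 14, Mg, BrCH2CH2Br (cat.), THF, reflux; 15, NaH, THF, 0 °C; combine, [1,1′-bis(diphenylphosphino)ferrocene]dichloropalladium PdCl2(dppf) (3 mol %), THF, 45 °C; aq. NH4Cl
Reagents that add atoms: none
Why: Grignard formation from the primary chloride and palladium-catalysed Kumada–Corriu coupling with the alkoxide of the alkenyl bromide forms the C12–C13 bond; no stereocentre is involved and the tetrasubstituted alkene is inert.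

Step 10
Reactants: 19 3-(trimethylsilyl)prop-2-ynal
Product: 20 (3R)-1-(trimethylsilyl)hex-5-en-1-yn-3-ol
Conditions: allylSnBu3 (1.2 equiv), Ti(Oi-Pr)4 (10 mol %), (R)-1,1′-bi-2-naphthol (20 mol %), 4 Å MS, CH2Cl2, −20 °C, 60 h; aq. NaHCO3
Reagents that add atoms: allyltributylstannane C=CC[Sn](CCCC)(CCCC)CCCC
Why: Keck asymmetric allylation, in which the (R)-binaphthol–titanium Lewis acid directs allyl transfer to one aldehyde face (the antipode that gives (R)-1-phenylbut-3-en-1-ol from benzaldehyde, the alkynyl group ranking like phenyl) and so sets C16 as (R).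

Step 11
Reactants: 20 (3R)-1-(trimethylsilyl)hex-5-en-1-yn-3-ol; 18 4-(Dec)-2-methylidenebutan-1-ol
Product: 22 [4-(Dec)-2-methylidenebutoxy](diphenyl){[(3R)-1-(trimethylsilyl)hex-5-en-1-yn-3-yl]oxy}silane, via chlorosilane 21 (not isolated)
Conditions: Ph2SiCl2 (1.05 equiv), Et3N, CH2Cl2, −78 → 0 °C with 20; then 18, Et3N, DMAP (cat.), 0 °C → rt
Reagents that add atoms: dichlorodiphenylsilane Cl[Si](Cl)(c1ccccc1)c1ccccc1
Why: Stepwise O-silylation (secondary alcohol first, then the primary allylic alcohol) gives the mixed diphenylsilylene acetal that tethers the two alkenes; no configuration is touched.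

Step 12
Reactants: 22 mixed silylene acetal
Product: 23 (5Z,8R)-5-[2-(Dec)ethyl]-2,2-diphenyl-8-[(trimethylsilyl)ethynyl]-1,3-dioxa-2-silacyclooct-5-ene
Conditions: second-generation Grubbs catalyst [1,3-bis(2,4,6-trimethylphenyl)imidazolidin-2-ylidene]dichloro(benzylidene)(tricyclohexylphosphine)ruthenium (10 mol %), PhMe (2 mM), 80 °C
Reagents that add atoms: none
Why: Temporary silicon-tethered ring-closing metathesis; closure to the eight-membered ring can only give the endocyclic cis trisubstituted alkene, which fixes C24 cis to C15, the (Z) geometry of the target.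

Step 13
Reactants: 23 cyclic silylene acetal
Product: 24 (2Z,5R)-2-[2-(Dec)ethyl]hept-2-en-6-yne-1,5-diol
Conditions: Bu4NF (3.3 equiv), THF, 0 °C → rt; aq. NH4Cl
Reagents that add atoms: none
Why: Fluoride-mediated desilylation cleaves both Si–O bonds of the tether and the C(sp)–SiMe3 bond, releasing the (Z)-diol with a terminal propargylic alcohol.

Step 14
Reactants: 24 (2Z,5R)-2-[2-(Dec)ethyl]hept-2-en-6-yne-1,5-diol
Product: 28 (5R)-4-{[dimethyl(propan-2-yloxy)silyl]methyl}-5-[(2Z)-5-(Dec)-3-(hydroxymethyl)pent-2-en-1-yl]furan-2(5H)-one, via bis(chloromagnesium) dialkoxide 25 (not isolated), via alkenylmagnesium chelate 26 (not isolated), via hydroxy acid 27 (not isolated)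
Conditions: i-PrMgCl (2.0 equiv), THF, 0 °C; ClMgCH2SiMe2(Oi-Pr) (3 equiv), CuI (20 mol %), THF, 0 °C → rt, 16 h; CO2 (gas), −20 °C → rt; 1 M HCl, rt
Reagents that add atoms: [dimethyl(propan-2-yloxy)silyl]methylmagnesium chloride CC(C)O[Si](C)(C)C[Mg]Cl; carbon dioxide O=C=O
Why: Copper-catalysed anti-carbomagnesiation of the propargylic alkoxide (Duboudin–Jousseaume reaction) adds the silylmethyl group to C17 and places magnesium on C18 cis to the C16 alkoxide, so that carboxylation and acidification give a γ-hydroxy acid that lactonises to the butenolide; C16 stays (R) because its C–O bond is never broken.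

Step 15
Reactants: 28 silylmethyl butenolide
Product: 29 16-epi-luffarin L, (5R)-4-(hydroxymethyl)-5-[(2Z)-5-(Dec)-3-(hydroxymethyl)pent-2-en-1-yl]furan-2(5H)-one
Conditions: 30 % H2O2, KF, KHCO3, THF/MeOH (1:1), rt
Reagents that add atoms: hydrogen peroxide OO
Why: Tamao–Fleming oxidation converts the C–Si bond of the alkoxysilane into C–OH under buffered peroxide conditions that are mild enough for the butenolide and its C16 stereocentre.

## Compound list

1 | 2-methylpropanal | CC(C)C=O | starting material
2 | pent-1-en-3-one | CCC(=O)C=C | starting material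
3 | 2,2-dimethyl-5-oxoheptanal | CCC(=O)CCC(C)(C)C=O | intermediate
4 | 2,4,4-trimethylcyclohex-2-en-1-one | CC1=CC(C)(C)CCC1=O | intermediate
5 | bromomagnesium (3S)-3-ethenyl-2,4,4-trimethylcyclohex-1-en-1-olate | C=C[C@@H]1C(C)=C(O[Mg]Br)CCC1(C)C | intermediate
6 | (3S)-3-ethenyl-2,4,4-trimethylcyclohex-1-en-1-yl trifluoromethanesulfonate | C=C[C@@H]1C(C)=C(OS(=O)(=O)C(F)(F)F)CCC1(C)C | intermediate
7 | (6S)-6-ethenyl-1,5,5-trimethylcyclohex-1-ene | C=C[C@@H]1C(C)=CCCC1(C)C | intermediate
8 | chloroacetaldehyde | ClCC=O | starting material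
9 | 1-chloropent-3-yn-2-ol (racemic) | CC#CC(O)CCl | intermediate
10 | 1-chloropent-3-yn-2-yl diethyl phosphate (racemic) | CC#CC(CCl)OP(=O)(OCC)OCC | intermediate
11 | 9-{2-[(1S)-2,6,6-trimethylcyclohex-2-en-1-yl]ethyl}-9-borabicyclo[3.3.1]nonane | B1(CC[C@@H]2C(C)=CCCC2(C)C)C2CCCC1CCC2 | intermediate
12 | (6S)-6-(6-chloro-3-methylhexa-3,4-dien-1-yl)-1,5,5-trimethylcyclohex-1-ene (both allene axial isomers) | ClCC=C=C(C)CC[C@@H]1C(C)=CCCC1(C)C | intermediate
13 | (2S)-1-bromo-2-(6-chloro-3-methylhexa-3,4-dien-1-yl)-1,3,3-trimethylcyclohexane (mixture at C1 and at the allene axis) | ClCC=C=C(C)CC[C@@H]1C(C)(Br)CCCC1(C)C | intermediate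
14 | (4aS,8aS)-1-(2-chloroethyl)-2,5,5,8a-tetramethyl-3,4,4a,5,6,7,8,8a-octahydronaphthalene (Dec-CH2CH2Cl) | CC1=C(CCCl)[C@@]2(C)CCCC(C)(C)[C@@H]2CC1 | intermediate
15 | 2-bromoprop-2-en-1-ol | C=C(Br)CO | starting material
16 | sodium 2-bromoprop-2-en-1-olate | [Na+].[O-]CC(Br)=C | intermediate
17 | [2-(Dec)ethyl]magnesium chloride | CC1=C(CC[Mg]Cl)[C@@]2(C)CCCC(C)(C)[C@@H]2CC1 | intermediate
18 | 4-(Dec)-2-methylidenebutan-1-ol | CC1=C(CCC(=C)CO)[C@@]2(C)CCCC(C)(C)[C@@H]2CC1 | intermediate
19 | 3-(trimethylsilyl)prop-2-ynal | O=CC#C[Si](C)(C)C | starting material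
20 | (3R)-1-(trimethylsilyl)hex-5-en-1-yn-3-ol | C=CC[C@@H](O)C#C[Si](C)(C)C | intermediate
21 | chloro(diphenyl){[(3R)-1-(trimethylsilyl)hex-5-en-1-yn-3-yl]oxy}silane | C=CC[C@@H](O[Si](Cl)(c1ccccc1)c1ccccc1)C#C[Si](C)(C)C | intermediate
22 | [4-(Dec)-2-methylidenebutoxy](diphenyl){[(3R)-1-(trimethylsilyl)hex-5-en-1-yn-3-yl]oxy}silane | CC1=C(CCC(=C)CO[Si](O[C@H](CC=C)C#C[Si](C)(C)C)(c3ccccc3)c3ccccc3)[C@@]2(C)CCCC(C)(C)[C@@H]2CC1 | intermediate
23 | (5Z,8R)-5-[2-(Dec)ethyl]-2,2-diphenyl-8-[(trimethylsilyl)ethynyl]-1,3-dioxa-2-silacyclooct-5-ene | CC1=C(CC/C3=C/C[C@H](C#C[Si](C)(C)C)O[Si](c4ccccc4)(c4ccccc4)OC3)[C@@]2(C)CCCC(C)(C)[C@@H]2CC1 | intermediate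
24 | (2Z,5R)-2-[2-(Dec)ethyl]hept-2-en-6-yne-1,5-diol | CC1=C(CC/C(=C/C[C@@H](O)C#C)CO)[C@@]2(C)CCCC(C)(C)[C@@H]2CC1 | intermediate
25 | bis(chloromagnesium) dialkoxide of 24 | CC1=C(CC/C(=C/C[C@@H](O[Mg]Cl)C#C)CO[Mg]Cl)[C@@]2(C)CCCC(C)(C)[C@@H]2CC1 | intermediate
26 | alkenylmagnesium chelate (silylmethyl on C17, MgCl on C18 cis to the C16 alkoxide) | CC1=C(CC/C(=C/C[C@@H](O[Mg]Cl)/C(C[Si](C)(C)OC(C)C)=C\[Mg]Cl)CO[Mg]Cl)[C@@]2(C)CCCC(C)(C)[C@@H]2CC1 | intermediate
27 | (2E,4R,6Z)-9-(Dec)-3-{[dimethyl(propan-2-yloxy)silyl]methyl}-4-hydroxy-7-(hydroxymethyl)nona-2,6-dienoic acid (CO2H cis to C4) | CC1=C(CC/C(=C/C[C@@H](O)/C(C[Si](C)(C)OC(C)C)=C\C(O)=O)CO)[C@@]2(C)CCCC(C)(C)[C@@H]2CC1 | intermediate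
28 | (5R)-4-{[dimethyl(propan-2-yloxy)silyl]methyl}-5-[(2Z)-5-(Dec)-3-(hydroxymethyl)pent-2-en-1-yl]furan-2(5H)-one | CC1=C(CC/C(=C/C[C@H]3OC(=O)C=C3C[Si](C)(C)OC(C)C)CO)[C@@]2(C)CCCC(C)(C)[C@@H]2CC1 | intermediate
29 | 16-epi-luffarin L, (5R)-4-(hydroxymethyl)-5-[(2Z)-5-(Dec)-3-(hydroxymethyl)pent-2-en-1-yl]furan-2(5H)-one | CC1=C(CC/C(=C/C[C@H]2OC(=O)C=C2CO)CO)[C@@]2(C)CCCC(C)(C)[C@@H]2CC1 | target

## Step count and risks

Total step count: 15. Longest linear sequence: 12 steps (steps 1, 2, 3, 6, 7, 8, 9, 11, 12, 13, 14, 15).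

The three steps most likely to fail:

Step 8, the radical ring closure. The six-membered closure onto the allene is slow, so direct reduction of the tertiary radical by Bu3SnH competes, and hydrogen transfer to the allyl radical could also occur at C8. The fallback is polar; it sets out from 13 and comes back at 14. The tertiary bromide is ionised with Et2AlCl in CH2Cl2 at −78 °C in the presence of Et3SiH, so that the C10 cation adds to the central allene carbon through the same chair-like arrangement and the resulting allyl cation is reduced by the silane at C11 (cation–allene cyclisation with ionic hydrogenation). This fallback makes no new compound (F0).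

Step 2, the asymmetric vinyl conjugate addition. The enone is hindered and α-substituted, so conversion and enantioselectivity are uncertain, and the enolate triflation must follow in the same flask. The fallback sets out from 4 and comes back at 7, replacing steps 2 and 3. Corey–Bakshi–Shibata reduction of 4 with (R)-1-methyl-3,3-diphenyltetrahydro-1H,3H-pyrrolo[1,2-c][1,3,2]oxazaborole and BH3·SMe2 gives (1S)-2,4,4-trimethylcyclohex-2-en-1-ol F1. Esterification with picolinic acid (DCC, DMAP) gives (1S)-2,4,4-trimethylcyclohex-2-en-1-yl pyridine-2-carboxylate F2. Vinylmagnesium bromide with CuBr·SMe2 in THF at −40 °C then displaces the picolinate by anti-SN2′ substitution with 1,3-chirality transfer, delivering the vinyl group to C5 on the face opposite the departing oxygen and giving 7 directly.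

Step 15, the Tamao oxidation. The silylmethyl group is vinylogously α to the lactone carbonyl, so fluoride may cleave the C–Si bond and give the 4-methyl butenolide instead of the alcohol. The fallback sets out from 24 and comes back at the target 29. The copper-catalysed anti-carbomagnesiation of 24 is quenched with I2 instead of CO2, giving (2Z,5R,6E)-2-[2-(Dec)ethyl]-6-{[dimethyl(propan-2-yloxy)silyl]methyl}-7-iodohepta-2,6-diene-1,5-diol F3, an ordinary allylsilane. Tamao oxidation (H2O2, KF, KHCO3) of F3 gives (2Z,5R,6Z)-2-[2-(Dec)ethyl]-6-(hydroxymethyl)-7-iodohepta-2,6-diene-1,5-diol F4. Palladium-catalysed carbonylative lactonisation (Pd(PPh3)4, CO 1 atm, K2CO3, THF, 50 °C) then closes the butenolide onto the C16 hydroxyl, which is cis to the iodide, and gives 29.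

Further compounds
F0 | step 8 | none | none
F1 | step 2 | (1S)-2,4,4-trimethylcyclohex-2-en-1-ol | O[C@H]1CCC(C)(C)C=C1C
F2 | step 2 | (1S)-2,4,4-trimethylcyclohex-2-en-1-yl pyridine-2-carboxylate | O=C(O[C@H]1CCC(C)(C)C=C1C)c1ccccn1
F3 | step 15 | (2Z,5R,6E)-2-[2-(Dec)ethyl]-6-{[dimethyl(propan-2-yloxy)silyl]methyl}-7-iodohepta-2,6-diene-1,5-diol | CC1=C(CC/C(=C/C[C@@H](O)/C(C[Si](C)(C)OC(C)C)=C\I)CO)[C@@]2(C)CCCC(C)(C)[C@@H]2CC1
F4 | step 15 | (2Z,5R,6Z)-2-[2-(Dec)ethyl]-6-(hydroxymethyl)-7-iodohepta-2,6-diene-1,5-diol | CC1=C(CC/C(=C/C[C@@H](O)/C(CO)=C\I)CO)[C@@]2(C)CCCC(C)(C)[C@@H]2CC1
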